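**Plan**
- Retrosynthesis: after the silyl ether and the C5 methyl ether are removed, ring C of the chromone is cut at C8a–O1, C4a–C4 and O1–C2. This gives 3,5-dimethoxybenzyne (from ortho-silyl triflate 8) and the chiral ynoic acid 16. Acid 16 is cut at the carboxyl–alkyne bond (CO2) and at the propargylic C–C bond (acetylide plus terminal epoxide 11).
- Enabling feature: in ring A, C4a and C8a are neighbouring carbons that carry the C4 acyl carbon and O1, which is what an aryne takes up across its triple bond. The C5 oxygen next to C4a decides which aryne carbon receives which.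
- Forward order: ring A is bought as 3,5-dimethoxyphenol and converted to the silyl triflate (steps 1–3). The side chain is built from methyl hept-6-enoate (steps 4–9). Ring C is closed in step 10, and steps 11–12 free the C5 phenol and the carbinol.
- Stereochemistry: the single (R) centre is fixed by hydrolytic kinetic resolution of the terminal epoxide (step 5). It is retained in the SN2 opening at the other epoxide carbon and is not touched afterwards.

Key step: step 10

Remark: the (R,R)-configured cobalt salen catalyst is assumed to leave the (R)-epoxide, as is usual for terminal alkyl epoxides; Mosher ester analysis of 13 would confirm this before material is carried on. Ring atoms are given in chromone numbering.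

**Route**

Step 1
Reactants: 1 3,5-dimethoxyphenol
Product: 2 3,5-dimethoxyphenyl isopropylcarbamate
Conditions: i-PrNCO, Et3N (cat.), CH2Cl2, rt
Reagents that add atoms: isopropyl isocyanate, CC(C)N=C=O
Why: Carbamoylation, in which the phenol adds to the isocyanate under amine catalysis to give the N-monosubstituted carbamate that later serves as a removable ortho-directing group.

Step 2
Reactants: 2 3,5-dimethoxyphenyl isopropylcarbamate
Product: 6 3,5-dimethoxy-2-(trimethylsilyl)phenyl isopropylcarbamate, via N-silyl carbamate 3 (not isolated), via aryllithium 4 (not isolated), via N-silyl C-silyl carbamate 5 (not isolated)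
Conditions: TBSOTf, TMEDA, Et2O, 0 °C to rt; then n-BuLi, TMEDA, −78 °C; Me3SiCl, −78 °C to rt; aq. NaHSO4
Reagents that add atoms: chlorotrimethylsilane, C[Si](C)(C)Cl
Why: Directed ortho-metalation, in which the N–H is first masked in the flask as the N-silyl carbamate, n-BuLi/TMEDA should then lithiate C2 (flanked by the carbamate oxygen and a methoxy group), Me3SiCl traps the aryllithium and the N–Si bond is hydrolysed on acidic work-up.

Step 3
Reactants: 6 3,5-dimethoxy-2-(trimethylsilyl)phenyl isopropylcarbamate
Product: 8 3,5-dimethoxy-2-(trimethylsilyl)phenyl trifluoromethanesulfonate, via silylphenol 7 (not isolated)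
Conditions: DBU, Et2NH, MeCN, 40 °C; then PhNTf2, rt
Reagents that add atoms: N-phenylbis(trifluoromethanesulfonimide), O=S(=O)(N(c1ccccc1)S(=O)(=O)C(F)(F)F)C(F)(F)F
Why: E1cB carbamate cleavage followed by O-triflation in one pot, in which DBU deprotonates the N–H, the phenoxide is expelled together with isopropyl isocyanate that Et2NH scavenges as a urea, and PhNTf2 sulfonylates the phenoxide without disturbing the C–Si bond.

Step 4
Reactants: 9 methyl hept-6-enoate
Product: 10 rac-methyl 5-(oxiran-2-yl)pentanoate
Conditions: mCPBA, NaHCO3, CH2Cl2, 0 °C to rt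
Reagents that add atoms: meta-chloroperoxybenzoic acid, OOC(=O)c1cccc(Cl)c1
Why: Prilezhaev epoxidation of an unactivated terminal alkene by a peracid, to which the methyl ester is inert.

Step 5
Reactants: 10 rac-methyl 5-(oxiran-2-yl)pentanoate
Product: 11 methyl 5-[(2R)-oxiran-2-yl]pentanoate
Conditions: (R,R)-(salen)Co(OAc) 0.5 mol % [salen = N,N'-bis(3,5-di-tert-butylsalicylidene)cyclohexane-1,2-diamine dianion; generated from (R,R)-(salen)Co, AcOH, air], H2O 0.55 equiv, THF, 0 °C to rt
Reagents that add atoms: none
Why: Jacobsen hydrolytic kinetic resolution, in which the chiral trivalent cobalt salen catalyst hydrates the (S)-epoxide much faster, so the unreacted epoxide should be recovered as the (R)-enantiomer in high enantiomeric purity, which sets the only stereocentre of the target.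

Step 6
Reactants: 11 methyl 5-[(2R)-oxiran-2-yl]pentanoate
Product: 12 methyl (6R)-6-hydroxy-9-(trimethylsilyl)non-8-ynoate
Conditions: Me3SiC≡CH, n-BuLi, THF, −78 °C; BF3·OEt2; then 11, −78 °C; aq. NH4Cl
Reagents that add atoms: ethynyltrimethylsilane, C#C[Si](C)(C)C
Why: BF3-mediated epoxide alkynylation (Yamaguchi–Hirao), in which the alkynyl trifluoroborate opens the activated epoxide at its terminal carbon by SN2, so the C–O bond at the stereocentre is not broken and the (R) configuration is retained, while the methyl ester is not attacked at −78 °C.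

Step 7
Reactants: 12 methyl (6R)-6-hydroxy-9-(trimethylsilyl)non-8-ynoate
Product: 13 methyl (6R)-6-hydroxynon-8-ynoate
Conditions: K2CO3 (cat.), MeOH, 0 °C to rt
Reagents that add atoms: none
Why: Base-catalysed protodesilylation of the alkynylsilane by methoxide, under which the methyl ester can only exchange with itself.

Step 8
Reactants: 13 methyl (6R)-6-hydroxynon-8-ynoate
Product: 14 methyl (6R)-6-[(tert-butyldimethylsilyl)oxy]non-8-ynoate
Conditions: TBSCl, imidazole, DMF, rt
Reagents that add atoms: tert-butyldimethylsilyl chloride, CC(C)(C)[Si](C)(C)Cl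
Why: Standard imidazole-promoted O-silylation, which masks the carbinol so that it cannot be O-arylated by the aryne or act as a nucleophile later.

Step 9
Reactants: 14 methyl (6R)-6-[(tert-butyldimethylsilyl)oxy]non-8-ynoate
Product: 16 (5R)-5-[(tert-butyldimethylsilyl)oxy]-10-methoxy-10-oxodec-2-ynoic acid, via caesium ynoate 15 (not isolated)
Conditions: CO2 (2 atm), AgI (2 mol %), Cs2CO3 (1.5 equiv), DMF, 50 °C; then cold 1 M HCl to pH 3
Reagents that add atoms: carbon dioxide, O=C=O
Why: Direct C–H carboxylation of a terminal alkyne, a known reaction for alkyl alkynes, in which Cs2CO3 deprotonates the silver-bound alkyne and the silver acetylide inserts CO2 to give the caesium ynoate, conditions that an ester and a silyl ether should tolerate.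

Step 10
Reactants: 8 3,5-dimethoxy-2-(trimethylsilyl)phenyl trifluoromethanesulfonate; 16 (5R)-5-[(tert-butyldimethylsilyl)oxy]-10-methoxy-10-oxodec-2-ynoic acid
Product: 19 methyl (6R)-6-[(tert-butyldimethylsilyl)oxy]-7-(5,7-dimethoxy-4-oxo-4H-chromen-2-yl)heptanoate, via 3,5-dimethoxybenzyne 17 (not isolated), via ortho-hydroxyaryl ynone 18 (not isolated)
Conditions: 8 (1.8 equiv), CsF (5 equiv), THF, sealed tube, 110–125 °C; then Et2NH, EtOH, rt
Reagents that add atoms: none
Why: Proposed new method: fluoride removes the silyl group of 8 and triflate leaves to give aryne 17, and the caesium carboxylate of 16 adds through oxygen to the aryne carbon remote from the flanking methoxy group (future C8a), which places the aryl anion at future C4a where the ortho methoxy group stabilises it inductively. That anion attacks the adjacent ester carbonyl through a four-membered benzoxetene alkoxide, which opens to the ortho-acyl phenoxide 18, so C8a–O1 and C4a–C4 arise in one insertion event. The phenoxide then adds 6-endo-dig to the β-carbon of the ynone (O1–C2) and protonation at C3 completes ring C. The closest known reactions are aryne insertion into the C–O bond of carboxylic acids to give ortho-hydroxyaryl ketones and the base- or amine-mediated 6-endo cyclisation of ortho-hydroxyaryl ynones to chromones; the unproven part is running both in one flask on a functionalised alkyl 2-ynoic acid. No stereocentre is formed, and the silyloxy-bearing centre has no acidic hydrogen and should pass through unchanged. The step needs regioselective aryne capture, which the methoxy group next to the triple bond secures, and 6-endo rather than 5-exo closure, which is favoured for an alkyl ynone in aprotic medium and is backed up by the diethylamine finish through an enaminone.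

Step 11
Reactants: 19 methyl (6R)-6-[(tert-butyldimethylsilyl)oxy]-7-(5,7-dimethoxy-4-oxo-4H-chromen-2-yl)heptanoate
Product: 20 methyl (6R)-6-[(tert-butyldimethylsilyl)oxy]-7-(5-hydroxy-7-methoxy-4-oxo-4H-chromen-2-yl)heptanoate
Conditions: BCl3 (1 M in CH2Cl2, 2 equiv), CH2Cl2, −78 to 0 °C; ice/aq. NaHCO3
Reagents that add atoms: none
Why: Chelation-controlled ether cleavage, in which BCl3 binds the C4 carbonyl and the peri C5 methoxy oxygen in a six-membered chelate and chloride removes only that methyl group, the C7 methyl ether and the methyl ester lacking such activation, while any silyl ether lost here would only anticipate step 12.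

Step 12
Reactants: 20 methyl (6R)-6-[(tert-butyldimethylsilyl)oxy]-7-(5-hydroxy-7-methoxy-4-oxo-4H-chromen-2-yl)heptanoate
Product: 21 penithochromone O, methyl (6R)-6-hydroxy-7-(5-hydroxy-7-methoxy-4-oxo-4H-chromen-2-yl)heptanoate
Conditions: HF·pyridine, pyridine, THF, 0 °C to rt
Reagents that add atoms: none
Why: Fluoride-driven Si–O cleavage under buffered, mildly acidic conditions, which avoids base-induced E1cB loss of the hydroxyl group β to the acidic C2 methylene and leaves the stereocentre untouched.

**Compound list**

1 | 3,5-dimethoxyphenol | COc1cc(O)cc(OC)c1 | starting material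
2 | 3,5-dimethoxyphenyl isopropylcarbamate | COc1cc(OC)cc(OC(=O)NC(C)C)c1 | intermediate
3 | N-silyl carbamate: 3,5-dimethoxyphenyl N-(tert-butyldimethylsilyl)-N-isopropylcarbamate (not isolated) | COc1cc(OC)cc(OC(=O)N(C(C)C)[Si](C)(C)C(C)(C)C)c1 | intermediate
4 | aryllithium: 2-lithio-3,5-dimethoxyphenyl N-(tert-butyldimethylsilyl)-N-isopropylcarbamate (not isolated) | COc1cc(OC)c([Li])c(OC(=O)N(C(C)C)[Si](C)(C)C(C)(C)C)c1 | intermediate
5 | N-silyl C-silyl carbamate: 3,5-dimethoxy-2-(trimethylsilyl)phenyl N-(tert-butyldimethylsilyl)-N-isopropylcarbamate (not isolated) | COc1cc(OC)c([Si](C)(C)C)c(OC(=O)N(C(C)C)[Si](C)(C)C(C)(C)C)c1 | intermediate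
6 | 3,5-dimethoxy-2-(trimethylsilyl)phenyl isopropylcarbamate | COc1cc(OC)c([Si](C)(C)C)c(OC(=O)NC(C)C)c1 | intermediate
7 | silylphenol: 3,5-dimethoxy-2-(trimethylsilyl)phenol, present as its DBU salt (not isolated) | COc1cc(OC)c([Si](C)(C)C)c(O)c1 | intermediate
8 | 3,5-dimethoxy-2-(trimethylsilyl)phenyl trifluoromethanesulfonate | COc1cc(OC)c([Si](C)(C)C)c(OS(=O)(=O)C(F)(F)F)c1 | intermediate
9 | methyl hept-6-enoate | COC(=O)CCCCC=C | starting material
10 | rac-methyl 5-(oxiran-2-yl)pentanoate | COC(=O)CCCCC1CO1 | intermediate
11 | methyl 5-[(2R)-oxiran-2-yl]pentanoate | COC(=O)CCCC[C@@H]1CO1 | intermediate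
12 | methyl (6R)-6-hydroxy-9-(trimethylsilyl)non-8-ynoate | COC(=O)CCCC[C@@H](O)CC#C[Si](C)(C)C | intermediate
13 | methyl (6R)-6-hydroxynon-8-ynoate | COC(=O)CCCC[C@@H](O)CC#C | intermediate
14 | methyl (6R)-6-[(tert-butyldimethylsilyl)oxy]non-8-ynoate | COC(=O)CCCC[C@@H](O[Si](C)(C)C(C)(C)C)CC#C | intermediate
15 | caesium ynoate: caesium (5R)-5-[(tert-butyldimethylsilyl)oxy]-10-methoxy-10-oxodec-2-ynoate (not isolated) | COC(=O)CCCC[C@@H](O[Si](C)(C)C(C)(C)C)CC#CC(=O)[O-].[Cs+] | intermediate
16 | (5R)-5-[(tert-butyldimethylsilyl)oxy]-10-methoxy-10-oxodec-2-ynoic acid | COC(=O)CCCC[C@@H](O[Si](C)(C)C(C)(C)C)CC#CC(=O)O | intermediate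
17 | 3,5-dimethoxybenzyne (not isolated) | COC1=CC(OC)=CC#C1 | intermediate
18 | ortho-hydroxyaryl ynone: methyl (6R)-6-[(tert-butyldimethylsilyl)oxy]-10-(2-hydroxy-4,6-dimethoxyphenyl)-10-oxodec-8-ynoate, present as its caesium phenoxide (not isolated) | COC(=O)CCCC[C@@H](O[Si](C)(C)C(C)(C)C)CC#CC(=O)c1c(O)cc(OC)cc1OC | intermediate
19 | methyl (6R)-6-[(tert-butyldimethylsilyl)oxy]-7-(5,7-dimethoxy-4-oxo-4H-chromen-2-yl)heptanoate | COC(=O)CCCC[C@@H](O[Si](C)(C)C(C)(C)C)Cc1cc(=O)c2c(OC)cc(OC)cc2o1 | intermediate
20 | methyl (6R)-6-[(tert-butyldimethylsilyl)oxy]-7-(5-hydroxy-7-methoxy-4-oxo-4H-chromen-2-yl)heptanoate | COC(=O)CCCC[C@@H](O[Si](C)(C)C(C)(C)C)Cc1cc(=O)c2c(O)cc(OC)cc2o1 | intermediate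
21 | penithochromone O, methyl (6R)-6-hydroxy-7-(5-hydroxy-7-methoxy-4-oxo-4H-chromen-2-yl)heptanoate | COC(=O)CCCC[C@@H](O)Cc1cc(=O)c2c(O)cc(OC)cc2o1 | target

**Step count**

Total: 12 steps. Longest linear sequence: 9 steps (9 to 21, steps 4–12). The aryne precursor 8 is a 3-step branch (steps 1–3) that joins at step 10.

**Steps most likely to fail**

1. Step 10. The aryl anion may be protonated before it reaches the ester carbonyl, which would stop at plain O-arylation. The ynoate may decarboxylate or isomerise at its propargylic position at the temperature required, and the silyl ether may be lost to fluoride. In that case ring C would be made by the known palladium-catalysed carbonylative annulation of ortho-iodophenols with terminal alkynes. The fallback sets out from 1 and 14. Iodination of 1 (NIS, MeCN, 0 °C) and separation from the 4-iodo isomer should give 2-iodo-3,5-dimethoxyphenol F1. Phenol F1, alkyne 14 and CO (balloon) with PdCl2(PPh3)2 in Et2NH at 40–60 °C should undergo carbonylative Sonogashira coupling and amine-mediated 6-endo closure. This gives chromone 19 directly, where the route is rejoined.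

2. Step 9. Carboxylation may stay incomplete because CO2 is lost again on work-up, or the methyl ester may be saponified by carbonate and adventitious water. The carboxyl carbon would then be brought in together with the alkyne. The fallback sets out from epoxide 11. Lithiated tert-butyl propiolate (n-BuLi, THF, −90 °C) with BF3·OEt2 at −78 °C should open the epoxide at its terminal carbon to give 1-tert-butyl 10-methyl (5R)-5-hydroxydec-2-ynedioate F2. Silylation (TBSCl, imidazole, DMF) gives 1-tert-butyl 10-methyl (5R)-5-[(tert-butyldimethylsilyl)oxy]dec-2-ynedioate F3. Treatment with Me3SiOTf and 2,6-lutidine in CH2Cl2 and aqueous work-up removes only the tert-butyl ester, as isobutene, and returns to acid 16.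

3. Step 2. Metalation may occur at C4 between the two methoxy groups, or the carbamoyl group may migrate to carbon (anionic Fries rearrangement) on warming. The silyl group would then be delivered to C2 by a retro-Brook shift. The fallback sets out from 1. NBS in CH2Cl2 at −78 °C should give 2-bromo-3,5-dimethoxyphenol F4, to be separated from the 4-bromo isomer. Heating with HMDS in THF gives (2-bromo-3,5-dimethoxyphenoxy)trimethylsilane F5. n-BuLi in THF at −100 to −78 °C effects bromine–lithium exchange and 1,3 oxygen-to-carbon silyl migration to the lithium phenoxide of 7. Tf2O converts this in the same flask to triflate 8, where the route is rejoined.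

**Further compounds**

F1 | step 10 | 2-iodo-3,5-dimethoxyphenol | COc1cc(O)c(I)c(OC)c1
F2 | step 9 | 1-tert-butyl 10-methyl (5R)-5-hydroxydec-2-ynedioate | COC(=O)CCCC[C@@H](O)CC#CC(=O)OC(C)(C)C
F3 | step 9 | 1-tert-butyl 10-methyl (5R)-5-[(tert-butyldimethylsilyl)oxy]dec-2-ynedioate | COC(=O)CCCC[C@@H](O[Si](C)(C)C(C)(C)C)CC#CC(=O)OC(C)(C)C
F4 | step 2 | 2-bromo-3,5-dimethoxyphenol | COc1cc(O)c(Br)c(OC)c1
F5 | step 2 | (2-bromo-3,5-dimethoxyphenoxy)trimethylsilane | COc1cc(O[Si](C)(C)C)c(Br)c(OC)c1
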